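**Plan**
- Retrosynthesis: the two benzyl ethers (7-O and 3'-O) come off first; the pyran ring is then cut at C4–C4a and O1–C8a in one operation, giving ring-A iodide 19 and the C3-chiral bromohydrin 12. Bromohydrin 12 goes back through its C–Br bond to the prochiral oxetane 10, and 10 through the aryl–oxetane bond and the 3'-oxygen.
- Enabling feature: in ring A, C8a sits between C8 (bearing OMe) and C4a (bearing H). An iodide at C8a therefore has one blocked and one free ortho carbon, so alkylation goes to C4a and etherification to C8a.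
- Forward order: ring B is joined to the oxetane (steps 1–2), oxygenated at C3' and benzylated (steps 3–4), and the oxetane is opened asymmetrically (step 5). The ring-A iodide is made in three steps (6–8). The pyran ring closes in step 9, and debenzylation follows (step 10).
- Stereochemistry: the single stereocentre C3 is set in step 5 by catalyst-controlled desymmetrisation of the oxetane and is not a reacting centre afterwards.

Key step: step 9

Assumption: in step 5 the antipode of the squaramide catalyst that delivers the (S)-bromide is used; both antipodes are accessible, so the sense of induction only decides which one is taken.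

**Step 1**
Reactants: 1 1-bromo-2,4,5-trimethoxybenzene
Product: 4 (2,4,5-trimethoxyphenyl)boronic acid, via (2,4,5-trimethoxyphenyl)lithium 2 (not isolated), via lithium triisopropoxy(2,4,5-trimethoxyphenyl)borate 3 (not isolated)
Conditions: n-BuLi, THF, −78 °C; B(Oi-Pr)3, −78 °C → rt; dilute aq. HCl (to pH ~5)
Reagents that add atoms: triisopropyl borate CC(C)OB(OC(C)C)OC(C)C; water O
Why: Bromine–lithium exchange at −78 °C is faster than any ring deprotonation, and trapping the aryllithium with a trialkyl borate followed by mild hydrolysis is the standard lithiation–borylation route to an arylboronic acid.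

**Step 2**
Reactants: 4 (2,4,5-trimethoxyphenyl)boronic acid; 5 3-iodooxetane
Product: 6 3-(2,4,5-trimethoxyphenyl)oxetane
Conditions: NiI2 (6 mol %), trans-2-aminocyclohexanol·HCl (6 mol %), NaHMDS (2 equiv), i-PrOH, 80 °C
Reagents that add atoms: none
Why: Nickel-catalysed alkyl–aryl Suzuki–Miyaura coupling of secondary alkyl iodides with arylboronic acids under amino-alcohol ligand and alkoxide activation is established for 3-iodooxetane, whose ring-constrained alkylnickel intermediate resists β-hydride elimination.

**Step 3**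
Reactants: 6 3-(2,4,5-trimethoxyphenyl)oxetane
Product: 9 2,3,6-trimethoxy-5-(oxetan-3-yl)phenol, via [2,3,6-trimethoxy-5-(oxetan-3-yl)phenyl]lithium 7 (not isolated), via lithium trimethoxy[2,3,6-trimethoxy-5-(oxetan-3-yl)phenyl]borate 8 (not isolated)
Conditions: n-BuLi, TMEDA, THF, 0 °C; B(OMe)3, −78 °C → rt; aq. NaOH, H2O2, 0 °C → rt; NH4Cl work-up
Reagents that add atoms: hydrogen peroxide OO
Why: Directed ortho-metalation: C3' is the only ring C–H flanked by two methoxy groups and is lithiated in preference to C6', the oxetane is inert to n-BuLi in the absence of a Lewis acid, and borylation followed by basic peroxide oxidation turns the aryllithium into the phenol.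

**Step 4**
Reactants: 9 2,3,6-trimethoxy-5-(oxetan-3-yl)phenol
Product: 10 3-[3-(benzyloxy)-2,4,5-trimethoxyphenyl]oxetane
Conditions: BnBr, K2CO3, DMF, rt
Reagents that add atoms: benzyl bromide BrCc1ccccc1
Why: Williamson ether synthesis on the phenoxide, which masks the 3'-OH through the silyl bromide and palladium steps and is removable at the end together with the ring-A benzyl group.

**Step 5**
Reactants: 10 3-[3-(benzyloxy)-2,4,5-trimethoxyphenyl]oxetane
Product: 12 (2S)-2-[3-(benzyloxy)-2,4,5-trimethoxyphenyl]-3-bromopropan-1-ol, via trimethylsilyl ether 11 (not isolated)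
Conditions: chiral arylpyrrolidine-derived squaramide (5 mol %), TMSBr (1.1 equiv), t-BuOMe, −78 °C; then 1 M aq. HCl, THF, 0 °C
Reagents that add atoms: bromotrimethylsilane C[Si](C)(C)Br
Why: Enantioselective hydrogen-bond-donor catalysed ring opening of a prochiral 3-substituted oxetane: the chiral squaramide binds bromide and steers it to one of the two enantiotopic CH2–O carbons of the O-silylated oxetanium ion, so that C3 becomes stereogenic under catalyst control without itself reacting, and dilute acid then cleaves the labile primary trimethylsilyl ether.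

**Step 6**
Reactants: 13 1,3-dibromo-2-methoxybenzene (2,6-dibromoanisole)
Product: 16 3-bromo-2-methoxyphenol, via (3-bromo-2-methoxyphenyl)lithium 14 (not isolated), via lithium (3-bromo-2-methoxyphenyl)trimethoxyborate 15 (not isolated)
Conditions: n-BuLi (1.0 equiv), THF, −78 °C; B(OMe)3, −78 °C → rt; aq. NaOH, H2O2, 0 °C
Reagents that add atoms: hydrogen peroxide OO
Why: Selective mono bromine–lithium exchange with one equivalent of n-BuLi (the aryllithium formed is meta to the remaining bromine, so no aryne can form) followed by borylation–oxidation is a standard way to turn one C–Br bond into a phenol.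

**Step 7**
Reactants: 16 3-bromo-2-methoxyphenol
Product: 17 1-(benzyloxy)-3-bromo-2-methoxybenzene
Conditions: BnBr, K2CO3, DMF, rt
Reagents that add atoms: benzyl bromide BrCc1ccccc1
Why: Williamson ether synthesis; the benzyl ether is to be cleaved together with that of ring B in the final step.

**Step 8**
Reactants: 17 1-(benzyloxy)-3-bromo-2-methoxybenzene
Product: 19 1-(benzyloxy)-3-iodo-2-methoxybenzene, via [3-(benzyloxy)-2-methoxyphenyl]lithium 18 (not isolated)
Conditions: n-BuLi, THF, −78 °C; I2, −78 °C → rt
Reagents that add atoms: iodine II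
Why: Bromine–lithium exchange at −78 °C outpaces deprotonation of the benzylic ether CH2, and iodinolysis of the aryllithium gives the aryl iodide needed for fast, selective oxidative addition in the palladium/norbornene step.

**Step 9**
Reactants: 19 1-(benzyloxy)-3-iodo-2-methoxybenzene; 12 (2S)-2-[3-(benzyloxy)-2,4,5-trimethoxyphenyl]-3-bromopropan-1-ol (1.5 equiv)
Product: 20 (3S)-7-(benzyloxy)-3-[3-(benzyloxy)-2,4,5-trimethoxyphenyl]-8-methoxy-3,4-dihydro-2H-chromene
Conditions: Pd(OAc)2 (10 mol %), XPhos (20 mol %), norbornene (1 equiv), K2CO3 (3 equiv), MeCN, 70 °C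
Reagents that add atoms: none
Why: Proposed new method: Pd(0) adds to the C8a–I bond of 19 in preference to the alkyl bromide, norbornene inserts and C–H palladation at C4a gives the aryl-norbornyl palladacycle, which takes up the primary bromide of 12 by SN2-type oxidative addition to Pd(IV) and reductively eliminates to forge C4–C4a. With both ortho positions now substituted, norbornene is extruded by β-carbon elimination, and the tethered hydroxyl is deprotonated on Pd(II) to an aryl-palladium alkoxide that reductively eliminates to form C8a–O1. The closest known reaction type is the Catellani-type palladium/norbornene ortho-alkylation/ipso-etherification annulation of ortho-substituted aryl iodides with epoxides to 2,3-dihydrobenzofurans (and the related ring-forming ortho-alkylation/ipso-amination with bromoalkylamines), of which the three-carbon bromohydrin closing a six-membered ring is an extension. The pyran ring closes by C(aryl)–O reductive elimination from a seven-membered oxapalladacycle, and the bulky biaryl phosphine is chosen to favour this over β-hydride loss from the primary alkoxide. No stereocentre is formed: C3 lies one carbon from each reacting terminus and its C–H is not acidic enough for carbonate, so the configuration of 12 should be carried into 20. The step needs site selectivity, secured by the C8 methoxy group blocking the second ortho position, and alkylation faster than base-induced closure of 12 to the achiral oxetane, for which a mild, sparingly soluble carbonate and an excess of 12 are used.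

**Step 10**
Reactants: 20 (3S)-7-(benzyloxy)-3-[3-(benzyloxy)-2,4,5-trimethoxyphenyl]-8-methoxy-3,4-dihydro-2H-chromene
Product: 21 (3S)-3-(3-hydroxy-2,4,5-trimethoxyphenyl)-8-methoxy-3,4-dihydro-2H-chromen-7-ol (CNP0201239.1)
Conditions: H2 (1 atm), 10 % Pd/C, EtOAc/MeOH, rt
Reagents that add atoms: none
Why: Catalytic hydrogenolysis cleaves both benzylic C–O bonds, while the aryl methyl ethers, the aryl alkyl ether of the pyran ring and the C3 stereocentre (no benzylic heteroatom bond) are inert to H2 on Pd/C.

**Compound list**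
1 | 1-bromo-2,4,5-trimethoxybenzene | COc1cc(OC)c(OC)cc1Br | starting material
2 | (2,4,5-trimethoxyphenyl)lithium | COc1cc(OC)c(OC)cc1[Li] | intermediate
3 | lithium triisopropoxy(2,4,5-trimethoxyphenyl)borate | [Li+].COc1cc(OC)c(OC)cc1[B-](OC(C)C)(OC(C)C)OC(C)C | intermediate
4 | (2,4,5-trimethoxyphenyl)boronic acid | COc1cc(OC)c(OC)cc1B(O)O | intermediate
5 | 3-iodooxetane | IC1COC1 | starting material
6 | 3-(2,4,5-trimethoxyphenyl)oxetane | COc1cc(OC)c(OC)cc1C1COC1 | intermediate
7 | [2,3,6-trimethoxy-5-(oxetan-3-yl)phenyl]lithium | COc1c([Li])c(OC)c(OC)cc1C1COC1 | intermediate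
8 | lithium trimethoxy[2,3,6-trimethoxy-5-(oxetan-3-yl)phenyl]borate | [Li+].COc1c([B-](OC)(OC)OC)c(OC)c(OC)cc1C1COC1 | intermediate
9 | 2,3,6-trimethoxy-5-(oxetan-3-yl)phenol | COc1cc(C2COC2)c(OC)c(O)c1OC | intermediate
10 | 3-[3-(benzyloxy)-2,4,5-trimethoxyphenyl]oxetane | COc1cc(C2COC2)c(OC)c(OCc2ccccc2)c1OC | intermediate
11 | {(2S)-2-[3-(benzyloxy)-2,4,5-trimethoxyphenyl]-3-bromopropoxy}trimethylsilane | COc1cc([C@@H](CO[Si](C)(C)C)CBr)c(OC)c(OCc2ccccc2)c1OC | intermediate
12 | (2S)-2-[3-(benzyloxy)-2,4,5-trimethoxyphenyl]-3-bromopropan-1-ol | COc1cc([C@@H](CO)CBr)c(OC)c(OCc2ccccc2)c1OC | intermediate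
13 | 1,3-dibromo-2-methoxybenzene (2,6-dibromoanisole) | COc1c(Br)cccc1Br | starting material
14 | (3-bromo-2-methoxyphenyl)lithium | COc1c(Br)cccc1[Li] | intermediate
15 | lithium (3-bromo-2-methoxyphenyl)trimethoxyborate | [Li+].COc1c(Br)cccc1[B-](OC)(OC)OC | intermediate
16 | 3-bromo-2-methoxyphenol | COc1c(O)cccc1Br | intermediate
17 | 1-(benzyloxy)-3-bromo-2-methoxybenzene | COc1c(Br)cccc1OCc1ccccc1 | intermediate
18 | [3-(benzyloxy)-2-methoxyphenyl]lithium | COc1c([Li])cccc1OCc1ccccc1 | intermediate
19 | 1-(benzyloxy)-3-iodo-2-methoxybenzene | COc1c(I)cccc1OCc1ccccc1 | intermediate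
20 | (3S)-7-(benzyloxy)-3-[3-(benzyloxy)-2,4,5-trimethoxyphenyl]-8-methoxy-3,4-dihydro-2H-chromene | COc1cc([C@H]2COc3c(ccc(OCc4ccccc4)c3OC)C2)c(OC)c(OCc2ccccc2)c1OC | intermediate
21 | (3S)-3-(3-hydroxy-2,4,5-trimethoxyphenyl)-8-methoxy-3,4-dihydro-2H-chromen-7-ol | COc1cc([C@H]2COc3c(ccc(O)c3OC)C2)c(OC)c(O)c1OC | target

**Step count**
Total: 10 steps. Longest linear sequence: 7 steps (1, 2, 3, 4, 5, 9, 10), with the ring-A branch (6, 7, 8) converging at step 9.

**Steps most likely to fail**

Step 9. The β-branched primary bromide may add to the palladacycle too slowly. Base-induced cyclisation or HBr loss from 12, or β-hydride loss from the palladium alkoxide with ipso reduction of the arene, could then outrun the annulation. The fallback uses known reactions only, sets out from 12 and 17, and comes back at 20. Silylation of 12 (TBSCl, imidazole, DMF) would give tert-butyl{(2S)-2-[3-(benzyloxy)-2,4,5-trimethoxyphenyl]-3-bromopropoxy}dimethylsilane F1. Zinc insertion (Zn dust, LiCl, THF, 40 °C) would convert it into bromo{(2S)-2-[3-(benzyloxy)-2,4,5-trimethoxyphenyl]-3-[(tert-butyldimethylsilyl)oxy]propyl}zinc F2. In parallel, iodination of 17 para to the benzyloxy group (NIS, cat. TFA, MeCN) would give 1-(benzyloxy)-3-bromo-4-iodo-2-methoxybenzene F3. Negishi coupling of the zinc reagent at the C–I bond (Pd(OAc)2, SPhos, THF, rt) would form C4–C4a in {(2S)-3-[4-(benzyloxy)-2-bromo-3-methoxyphenyl]-2-[3-(benzyloxy)-2,4,5-trimethoxyphenyl]propoxy}(tert-butyl)dimethylsilane F4. TBAF in THF would free (2S)-3-[4-(benzyloxy)-2-bromo-3-methoxyphenyl]-2-[3-(benzyloxy)-2,4,5-trimethoxyphenyl]propan-1-ol F5. Intramolecular palladium-catalysed aryl etherification (Pd(OAc)2, a di-tert-butyl biaryl phosphine, Cs2CO3, toluene, 80 °C) would then close O1–C8a and deliver 20.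

Step 5. Bromide delivery to the two enantiotopic CH2–O carbons may be poorly discriminated. The ortho-methoxy, fully substituted aryl group crowds the catalyst-bound ion pair, and uncatalysed opening by TMSBr could compete. The fallback sets out from 10 and comes back at 12. Acid-catalysed hydrolysis of the oxetane (aq. H2SO4, dioxane, 60 °C) would give the prochiral 2-[3-(benzyloxy)-2,4,5-trimethoxyphenyl]propane-1,3-diol F6. Lipase-catalysed desymmetrising mono-acetylation (Pseudomonas lipase, vinyl acetate, i-Pr2O, rt) would give (2R)-2-[3-(benzyloxy)-2,4,5-trimethoxyphenyl]-3-hydroxypropyl acetate F7. If the enzyme prefers the other arm, hydrolysis of the diacetate by the same lipase gives the complementary monoacetate. Appel bromination (CBr4, PPh3, CH2Cl2, 0 °C) would give (2S)-2-[3-(benzyloxy)-2,4,5-trimethoxyphenyl]-3-bromopropyl acetate F8. Acid-catalysed methanolysis (HCl, MeOH, rt) would release 12 without exposing the bromohydrin to base.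

Step 2. Protodeboronation of the electron-rich, ortho-methoxy boronic acid in hot alkoxide/isopropanol may be faster than transmetalation to nickel. The fallback sets out from 1 and comes back at 6. Palladium-catalysed α-arylation of diethyl malonate with 1 (Pd(dba)2, P(t-Bu)3, K3PO4, toluene, 70 °C) would give diethyl 2-(2,4,5-trimethoxyphenyl)propanedioate F9. Reduction (LiAlH4, THF, 0 °C) would give 2-(2,4,5-trimethoxyphenyl)propane-1,3-diol F10. One-pot monotosylation and Williamson closure (n-BuLi, TsCl, THF, 0 °C; then n-BuLi, 60 °C) would pass through racemic 3-hydroxy-2-(2,4,5-trimethoxyphenyl)propyl 4-methylbenzenesulfonate F11 and give the oxetane 6.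

**Further compounds**
F1 | step 9 | tert-butyl{(2S)-2-[3-(benzyloxy)-2,4,5-trimethoxyphenyl]-3-bromopropoxy}dimethylsilane | COc1cc([C@@H](CO[Si](C)(C)C(C)(C)C)CBr)c(OC)c(OCc2ccccc2)c1OC
F2 | step 9 | bromo{(2S)-2-[3-(benzyloxy)-2,4,5-trimethoxyphenyl]-3-[(tert-butyldimethylsilyl)oxy]propyl}zinc | COc1cc([C@@H](CO[Si](C)(C)C(C)(C)C)C[Zn]Br)c(OC)c(OCc2ccccc2)c1OC
F3 | step 9 | 1-(benzyloxy)-3-bromo-4-iodo-2-methoxybenzene | COc1c(Br)c(I)ccc1OCc1ccccc1
F4 | step 9 | {(2S)-3-[4-(benzyloxy)-2-bromo-3-methoxyphenyl]-2-[3-(benzyloxy)-2,4,5-trimethoxyphenyl]propoxy}(tert-butyl)dimethylsilane | COc1cc([C@@H](CO[Si](C)(C)C(C)(C)C)Cc2ccc(OCc3ccccc3)c(OC)c2Br)c(OC)c(OCc2ccccc2)c1OC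
F5 | step 9 | (2S)-3-[4-(benzyloxy)-2-bromo-3-methoxyphenyl]-2-[3-(benzyloxy)-2,4,5-trimethoxyphenyl]propan-1-ol | COc1cc([C@@H](CO)Cc2ccc(OCc3ccccc3)c(OC)c2Br)c(OC)c(OCc2ccccc2)c1OC
F6 | step 5 | 2-[3-(benzyloxy)-2,4,5-trimethoxyphenyl]propane-1,3-diol | COc1cc(C(CO)CO)c(OC)c(OCc2ccccc2)c1OC
F7 | step 5 | (2R)-2-[3-(benzyloxy)-2,4,5-trimethoxyphenyl]-3-hydroxypropyl acetate | COc1cc([C@@H](COC(C)=O)CO)c(OC)c(OCc2ccccc2)c1OC
F8 | step 5 | (2S)-2-[3-(benzyloxy)-2,4,5-trimethoxyphenyl]-3-bromopropyl acetate | COc1cc([C@@H](COC(C)=O)CBr)c(OC)c(OCc2ccccc2)c1OC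
F9 | step 2 | diethyl 2-(2,4,5-trimethoxyphenyl)propanedioate | CCOC(=O)C(C(=O)OCC)c1cc(OC)c(OC)cc1OC
F10 | step 2 | 2-(2,4,5-trimethoxyphenyl)propane-1,3-diol | COc1cc(OC)c(OC)cc1C(CO)CO
F11 | step 2 | racemic 3-hydroxy-2-(2,4,5-trimethoxyphenyl)propyl 4-methylbenzenesulfonate | COc1cc(OC)c(OC)cc1C(CO)COS(=O)(=O)c1ccc(C)cc1
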